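**Direct plan and its weak points**

A direct plan would build an acyclic C20 tetraene A3 that already carries the C2 senecioate and a C13 formate, by alkylating the allylic sulfone A1 with the terpene-derived allylic chloride A2 and then removing the sulfone.
It would then close both rings at the very end in one cobalt-hydride hydrogen-atom-transfer, radical–polar crossover bicyclisation.
- The final bicyclisation would be the weakest step. It is an untested cascade that must select one of four alkenes, terminate as the Δ7 olefin, and let one remote equatorial C2 ester fix C5, C9 and C10, all on the most valuable intermediate.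
- The four-step linear run-up to sulfone A1 (two epoxide openings, then carboalumination and hydroxymethylation on a free alcohol) would be long for a fragment with one stereocentre.
- The sulfone alkylation and reductive desulfonylation, together with the formylation and deformylation, would spend four steps on one C–C bond, and the palladium hydride step risks allylic transposition.

**Retrosynthetic overview of the new route**

- Ring B is bought, not built: (S)-carvone supplies C5–C10, the C7=C8 olefin with its C17 methyl, the C5 stereocentre and, as the isopropenyl group, C4 with both future gem-dimethyl carbons.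
- C10 is made quaternary by two enolate alkylations (methyl, then allyl anti to the isopropenyl group), which fixes the trans C5/C10 relationship.
- Ring A is closed last: acid turns the isopropenyl group into the C4 cation, the allyl terminus forms C3–C4, and formate capture installs the equatorial C2 oxygen.
- The side chain C11–C16 (C13 from (S)-linalool, degraded to a C6 iodide) is joined at C9 by cross-coupling with the dienyl triflate of the carvone enone; a 1,4-hydrogenation then sets H-9 and leaves the C7=C8 olefin.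
- There is no polyene, no sulfone and no late cascade; C10, C2 and C9 are each set under the control of C5 of carvone.

Key step: step 3

Assumption: (S)-(+)-carvone and (S)-(+)-linalool are used as purchased single enantiomers; atom labels C1–C20 follow ent-labdane numbering (carvone C6 becomes C10, the carvone carbonyl becomes C9).

**Route**

Step 1
Reactants: 1 (S)-(+)-carvone
Product: 2 (5S,6RS)-2,6-dimethyl-5-(prop-1-en-2-yl)cyclohex-2-en-1-one (6-methylcarvone as C6 epimers)
Conditions: LiN(iPr)2 (1.1 equiv), THF, −78 °C; MeI (1.5 equiv), −78 to −20 °C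
Reagents that add atoms: iodomethane, CI
Why: Kinetic α′-deprotonation of the enone and C-methylation of the lithium enolate (enolate alkylation) places the future C20 methyl on C10, and the epimer ratio at this centre does not matter because it is enolised again in step 2.

Step 2
Reactants: 2 (5S,6RS)-2,6-dimethyl-5-(prop-1-en-2-yl)cyclohex-2-en-1-one
Product: 3 (5R,6R)-2,6-dimethyl-6-(prop-2-en-1-yl)-5-(prop-1-en-2-yl)cyclohex-2-en-1-one
Conditions: LiN(iPr)2 (1.2 equiv), THF, −78 °C; DMPU (3 equiv), allyl bromide (1.5 equiv), −78 to 0 °C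
Reagents that add atoms: allyl bromide, C=CCBr
Why: Alkylation of the tetrasubstituted lithium enolate should occur anti to the neighbouring isopropenyl group (1,2-induction from C5), so the allyl group (C1–C3) enters trans and the methyl ends cis to the isopropenyl group, which is the C5/C10 relationship of the trans-decalin.

Step 3
Reactants: 3 (5R,6R)-2,6-dimethyl-6-(prop-2-en-1-yl)-5-(prop-1-en-2-yl)cyclohex-2-en-1-one
Product: 4 (2R,4aR,8aR)-4,4,7,8a-tetramethyl-8-oxo-1,2,3,4,4a,5,8,8a-octahydronaphthalen-2-yl formate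
Conditions: HCO2H (98%, 0.05 M), 50 °C; evaporation, NaHCO3 work-up
Reagents that add atoms: formic acid, O=CO
Why: Formic acid protonates the 1,1-disubstituted isopropenyl group (the enone olefin is deactivated and the vinyl group is far less basic) to give the tertiary C4 cation, which thereby already carries both C4 methyl groups. The terminal allyl carbon (C3) attacks this cation in a 6-endo-trig closure through a chair transition state in which the C5 and C10 arms are both pseudo-equatorial on ring B and the C10 methyl is axial, so ring A closes trans-fused without touching C5 or C10. The developing secondary C2 cation is captured by formic acid anti to the new C3–C4 bond, that is equatorially and from the face away from the two syn-axial methyl groups (C10–CH3 and the axial C4–CH3), which sets (2R); the formate then serves as the protecting group for the next steps. The closest known reaction type is the formolytic cation–olefin cyclisation of 1,6-dienes, and of N-acyliminium ions onto terminal vinyl groups, which end as equatorial cyclohexyl formates. The step needs Markovnikov protonation of the isopropenyl group only and 6-endo attack (5-exo attack would give a primary cation); both follow from the substitution pattern of 3, and the trans arrangement of the two arms from step 2 leaves the trans-decalin as the only strain-free closure.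

Step 4
Reactants: 4 (2R,4aR,8aR)-4,4,7,8a-tetramethyl-8-oxo-1,2,3,4,4a,5,8,8a-octahydronaphthalen-2-yl formate
Product: 5 (2R,4aR,8aR)-4,4,7,8a-tetramethyl-8-[(trifluoromethanesulfonyl)oxy]-1,2,3,4,4a,8a-hexahydronaphthalen-2-yl formate
Conditions: Tf2O (1.3 equiv), 2,6-di-tert-butyl-4-methylpyridine (1.6 equiv), CH2Cl2, 0 °C to rt
Reagents that add atoms: trifluoromethanesulfonic anhydride, O=S(=O)(OS(=O)(=O)C(F)(F)F)C(F)(F)F
Why: O-Sulfonylation of the enone carbonyl followed by γ-deprotonation by the hindered pyridine (enol triflate formation; C10 is quaternary, so C6–H is the only proton that can be lost) should give the linear dienyl triflate with the formate ester untouched, as known for 2,6,6-trimethylcyclohex-2-enone.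

Step 5
Reactants: 6 (S)-(+)-linalool
Product: 7 (5S)-5-ethenyl-5-methyloxolan-2-ol (lactol as both anomers)
Conditions: O3 (1.0 equiv, Sudan Red 7B end point), CH2Cl2, −78 °C; Me2S (3 equiv), −78 °C to rt
Reagents that add atoms: ozone, [O-][O+]=O
Why: Ozonolysis cleaves the electron-rich trisubstituted alkene well before the vinyl group, and the resulting γ-hydroxy aldehyde closes to the lactol without touching the future C13 stereocentre.

Step 6
Reactants: 7 (5S)-5-ethenyl-5-methyloxolan-2-ol
Product: 8 (3S)-5-iodo-3-methylpent-1-en-3-yl formate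
Conditions: PhI(OAc)2 (1.1 equiv), I2 (1.0 equiv), cyclohexane–CH2Cl2 3:1, tungsten lamp, 20 °C
Reagents that add atoms: iodine, II
Why: In this Suárez hypoiodite fragmentation the anomeric alkoxy radical undergoes β-scission of the C2–C3 bond of the oxolane (driven by formation of the formate carbonyl), the primary radical is trapped by iodine, and the stereocentre, which now carries the formate, is not involved.

Step 7
Reactants: 8 (3S)-5-iodo-3-methylpent-1-en-3-yl formate
Product: 10 {[(3S)-5-iodo-3-methylpent-1-en-3-yl]oxy}trimethylsilane, via iodo alcohol 9 (not isolated)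
Conditions: K2CO3 (0.2 equiv), MeOH, 0 °C; concentrate; 1-(trimethylsilyl)imidazole (1.5 equiv), CH2Cl2, rt
Reagents that add atoms: 1-(trimethylsilyl)imidazole, C[Si](C)(C)n1ccnc1
Why: Transesterification removes the tertiary allylic formate, which zerovalent palladium would ionise in step 8, and silyl transfer caps the tertiary alcohol as a trimethylsilyl ether that tolerates zinc insertion and is later cleaved together with the C2 formate.

Step 8
Reactants: 5 (2R,4aR,8aR)-4,4,7,8a-tetramethyl-8-[(trifluoromethanesulfonyl)oxy]-1,2,3,4,4a,8a-hexahydronaphthalen-2-yl formate and 10 {[(3S)-5-iodo-3-methylpent-1-en-3-yl]oxy}trimethylsilane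
Product: 12 (2R,4aR,8aR)-4,4,7,8a-tetramethyl-8-{(3S)-3-methyl-3-[(trimethylsilyl)oxy]pent-4-en-1-yl}-1,2,3,4,4a,8a-hexahydronaphthalen-2-yl formate, via alkylzinc iodide 11 (not isolated)
Conditions: 10 (1.4 equiv), Zn dust (2.5 equiv), LiCl (1.5 equiv), THF, 40 °C; then 5 (1.0 equiv), Pd(OAc)2 (4 mol%), SPhos (8 mol%), THF–NMP 2:1, 45 °C
Reagents that add atoms: zinc, [Zn] (zinc of 11 only)
Why: LiCl-assisted zinc insertion into the primary iodide and Negishi sp3–sp2 coupling with the dienyl triflate join C11 to C9 with the diene in place; the alkylzinc iodide does not attack the formate, the bulky biarylphosphine helps reductive elimination at the hindered C9, and no stereocentre is formed or touched.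

Step 9
Reactants: 12 (2R,4aR,8aR)-4,4,7,8a-tetramethyl-8-{(3S)-3-methyl-3-[(trimethylsilyl)oxy]pent-4-en-1-yl}-1,2,3,4,4a,8a-hexahydronaphthalen-2-yl formate
Product: 13 (2R,4aR,8R,8aR)-4,4,7,8a-tetramethyl-8-{(3S)-3-methyl-3-[(trimethylsilyl)oxy]pent-4-en-1-yl}-1,2,3,4,4a,5,8,8a-octahydronaphthalen-2-yl formate
Conditions: (η6-naphthalene)Cr(CO)3 (15 mol%), H2 (40 atm), THF, 45 °C
Reagents that add atoms: none
Why: Chromium tricarbonyl-catalysed 1,4-hydrogenation of the homoannular (s-cis) diene should deliver both hydrogen atoms to C6 and C9 from the diene face opposite the axial C10 methyl, which sets (9R) with H-9 cis to H-5 and leaves the olefin at C7=C8, while the isolated vinyl group and both protecting groups are not substrates for this catalyst.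

Step 10
Reactants: 13 (2R,4aR,8R,8aR)-4,4,7,8a-tetramethyl-8-{(3S)-3-methyl-3-[(trimethylsilyl)oxy]pent-4-en-1-yl}-1,2,3,4,4a,5,8,8a-octahydronaphthalen-2-yl formate
Product: 14 (2R,4aR,8R,8aR)-8-[(3S)-3-hydroxy-3-methylpent-4-en-1-yl]-4,4,7,8a-tetramethyl-1,2,3,4,4a,5,8,8a-octahydronaphthalen-2-ol
Conditions: K2CO3 (1.5 equiv), MeOH, 0 °C to rt
Reagents that add atoms: none
Why: Base-catalysed methanolysis (transesterification and silyl ether solvolysis) removes the secondary formate and the tertiary trimethylsilyl ether in one operation without affecting any stereocentre.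

Step 11
Reactants: 14 (2R,4aR,8R,8aR)-8-[(3S)-3-hydroxy-3-methylpent-4-en-1-yl]-4,4,7,8a-tetramethyl-1,2,3,4,4a,5,8,8a-octahydronaphthalen-2-ol
Product: 15 target, (2R,4aR,8R,8aR)-8-[(3S)-3-hydroxy-3-methylpent-4-en-1-yl]-4,4,7,8a-tetramethyl-1,2,3,4,4a,5,8,8a-octahydronaphthalen-2-yl 3-methylbut-2-enoate
Conditions: 3-methylbut-2-enoic acid (1.5 equiv), DCC (1.5 equiv), DMAP (0.2 equiv), CH2Cl2, 0 °C to rt
Reagents that add atoms: 3-methylbut-2-enoic acid, CC(C)=CC(=O)O
Why: Steglich esterification acylates the equatorial secondary C2 alcohol with retention while the tertiary allylic C13 alcohol is too hindered to react, and carbodiimide activation avoids the ketene pathway that would deconjugate the acid.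

**Compound list**

1 | (S)-(+)-carvone, (5S)-2-methyl-5-(prop-1-en-2-yl)cyclohex-2-en-1-one | O=C1C(C)=CC[C@H](C(C)=C)C1 | starting material
2 | (5S,6RS)-2,6-dimethyl-5-(prop-1-en-2-yl)cyclohex-2-en-1-one (C6 epimers, methyl trans to isopropenyl expected as major) | O=C1C(C)=CC[C@H](C(C)=C)C1C | intermediate
3 | (5R,6R)-2,6-dimethyl-6-(prop-2-en-1-yl)-5-(prop-1-en-2-yl)cyclohex-2-en-1-one (allyl trans, methyl cis to isopropenyl) | O=C1C(C)=CC[C@H](C(C)=C)[C@]1(CC=C)C | intermediate
4 | (2R,4aR,8aR)-4,4,7,8a-tetramethyl-8-oxo-1,2,3,4,4a,5,8,8a-octahydronaphthalen-2-yl formate (trans-fused, equatorial formate) | O=C1C(C)=CC[C@@H]2C(C)(C)C[C@@H](OC=O)C[C@@]12C | intermediate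
5 | (2R,4aR,8aR)-4,4,7,8a-tetramethyl-8-[(trifluoromethanesulfonyl)oxy]-1,2,3,4,4a,8a-hexahydronaphthalen-2-yl formate | O=S(=O)(OC1=C(C)C=C[C@@H]2C(C)(C)C[C@@H](OC=O)C[C@@]12C)C(F)(F)F | intermediate
6 | (S)-(+)-linalool, (3S)-3,7-dimethylocta-1,6-dien-3-ol | C=C[C@@](C)(O)CCC=C(C)C | starting material
7 | (5S)-5-ethenyl-5-methyloxolan-2-ol (both anomers) | C=C[C@@]1(C)OC(O)CC1 | intermediate
8 | (3S)-5-iodo-3-methylpent-1-en-3-yl formate | C=C[C@@](C)(OC=O)CCI | intermediate
9 | (3S)-5-iodo-3-methylpent-1-en-3-ol | C=C[C@@](C)(O)CCI | intermediate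
10 | {[(3S)-5-iodo-3-methylpent-1-en-3-yl]oxy}trimethylsilane | C=C[C@@](C)(O[Si](C)(C)C)CCI | intermediate
11 | {(3S)-3-methyl-3-[(trimethylsilyl)oxy]pent-4-en-1-yl}zinc iodide (LiCl complex in THF) | C=C[C@@](C)(O[Si](C)(C)C)CC[Zn]I | intermediate
12 | (2R,4aR,8aR)-4,4,7,8a-tetramethyl-8-{(3S)-3-methyl-3-[(trimethylsilyl)oxy]pent-4-en-1-yl}-1,2,3,4,4a,8a-hexahydronaphthalen-2-yl formate | C=C[C@@](C)(O[Si](C)(C)C)CCC1=C(C)C=C[C@@H]2C(C)(C)C[C@@H](OC=O)C[C@@]12C | intermediate
13 | (2R,4aR,8R,8aR)-4,4,7,8a-tetramethyl-8-{(3S)-3-methyl-3-[(trimethylsilyl)oxy]pent-4-en-1-yl}-1,2,3,4,4a,5,8,8a-octahydronaphthalen-2-yl formate | C=C[C@@](C)(O[Si](C)(C)C)CC[C@@H]1C(C)=CC[C@@H]2C(C)(C)C[C@@H](OC=O)C[C@@]12C | intermediate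
14 | (2R,4aR,8R,8aR)-8-[(3S)-3-hydroxy-3-methylpent-4-en-1-yl]-4,4,7,8a-tetramethyl-1,2,3,4,4a,5,8,8a-octahydronaphthalen-2-ol (ent-labda-7,14-diene-2,13-diol, 2-OH equatorial) | C=C[C@@](C)(O)CC[C@@H]1C(C)=CC[C@@H]2C(C)(C)C[C@@H](O)C[C@@]12C | intermediate
15 | 13-hydroxy-ent-labda-7,14-dien-2-yl 3-methylbut-2-enoate (2R,5R,9R,10R,13S), CNP0252389.1 | C=C[C@@](C)(O)CC[C@@H]1C(C)=CC[C@@H]2C(C)(C)C[C@@H](OC(=O)C=C(C)C)C[C@@]12C | target

**Step count and risks**

Total step count: 11. Longest linear sequence: 8 (steps 1–4 and 8–11).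

Steps most likely to fail:

1. Step 3 (ring A closure). Reversible proton loss from the C4 cation towards C5 could scramble the ring-fusion centre, and elimination and re-addition at the secondary C2 cation could erode the position and configuration of the formate.
   The fallback sets out from 2 and returns at 4, with a chloro-olefin terminator so that no free secondary cation is involved. Alkylation of 2 (LiN(iPr)2; 2,3-dichloropropene, NaI) should give (5R,6R)-6-(2-chloroprop-2-en-1-yl)-2,6-dimethyl-5-(prop-1-en-2-yl)cyclohex-2-en-1-one F1. Its chloro-olefin annulation (90% H2SO4, 0 °C) ends at a chlorine-stabilised C2 cation that is hydrolysed to the trans-fused enedione (4aR,8aR)-4,4,7,8a-tetramethyl-3,4,4a,5-tetrahydronaphthalene-2,8(1H,8aH)-dione F2. NaBH4 (MeOH, −40 °C) should reduce only the saturated C2 ketone, from the face opposite the two axial methyl groups, to the axial alcohol (4aR,7S,8aR)-7-hydroxy-2,5,5,8a-tetramethyl-4a,5,6,7,8,8a-hexahydronaphthalen-1(4H)-one F3. A Mitsunobu inversion with formic acid (PPh3, DIAD) would then give 4.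

2. Step 6 (alkoxy-radical fragmentation). Acetyl hypoiodite could add to the vinyl group, and the lactol could be over-oxidised to the lactone, in competition with β-scission.
   The fallback sets out from 7 and returns at 8, generating the same alkoxy radical without electrophilic halogen. Peroxide exchange (50% H2O2, catalytic H2SO4, Et2O, 0 °C) should give (5S)-5-ethenyl-2-hydroperoxy-5-methyloxolane F4. Redox fragmentation with FeSO4·7H2O and CuCl2 (MeOH–H2O, 0 °C; β-scission, then chlorine-atom transfer from CuCl2) should give (3S)-5-chloro-3-methylpent-1-en-3-yl formate F5. Finkelstein exchange (NaI, acetone, reflux) would give 8.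

3. Step 9 (1,4-hydrogenation). Hydrogen delivery to the hindered, fully substituted diene terminus C9 could be slow or not face-selective, or the double bond could migrate. The same detour also bypasses steps 4 and 8 should the hindered triflate resist formation or coupling.
   The fallback sets out from 4 (with 10) and returns at 14, replacing cross-coupling and hydrogenation by carbonyl addition, oxidative transposition and enone reduction.
   - K2CO3/MeOH would free the hydroxy enone (4aR,7R,8aR)-7-hydroxy-2,5,5,8a-tetramethyl-4a,5,6,7,8,8a-hexahydronaphthalen-1(4H)-one F6, and TBSCl/imidazole would give its tert-butyldimethylsilyl ether F7.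
   - The organocerium reagent from 10 (t-BuLi, then CeCl3, THF, −78 °C) would add to the C9 carbonyl to give the tertiary allylic alcohol F8.
   - Buffered pyridinium chlorochromate (C5H5NH[CrO3Cl], NaOAc) would transpose it oxidatively (Babler–Dauben oxidation) to the C7 enone F9.
   - Li/NH3 would protonate C9 axially (H-9 cis to H-5), and PhNTf2 would trap the C7 enolate as the enol triflate F10.
   - Pd(OAc)2/PPh3 with Bu3N and HCO2H would reduce the triflate to the bis-silyl ether F11, and Bu4NF would give 14.

Further compounds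
F1 | step 3 | (5R,6R)-6-(2-chloroprop-2-en-1-yl)-2,6-dimethyl-5-(prop-1-en-2-yl)cyclohex-2-en-1-one | O=C1C(C)=CC[C@H](C(C)=C)[C@]1(CC(Cl)=C)C
F2 | step 3 | (4aR,8aR)-4,4,7,8a-tetramethyl-3,4,4a,5-tetrahydronaphthalene-2,8(1H,8aH)-dione | O=C1C(C)=CC[C@@H]2C(C)(C)CC(=O)C[C@@]12C
F3 | step 3 | (4aR,7S,8aR)-7-hydroxy-2,5,5,8a-tetramethyl-4a,5,6,7,8,8a-hexahydronaphthalen-1(4H)-one (axial alcohol) | O=C1C(C)=CC[C@@H]2C(C)(C)C[C@H](O)C[C@@]12C
F4 | step 6 | (5S)-5-ethenyl-2-hydroperoxy-5-methyloxolane | C=C[C@@]1(C)OC(OO)CC1
F5 | step 6 | (3S)-5-chloro-3-methylpent-1-en-3-yl formate | C=C[C@@](C)(OC=O)CCCl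
F6 | step 9 | (4aR,7R,8aR)-7-hydroxy-2,5,5,8a-tetramethyl-4a,5,6,7,8,8a-hexahydronaphthalen-1(4H)-one (equatorial alcohol) | O=C1C(C)=CC[C@@H]2C(C)(C)C[C@@H](O)C[C@@]12C
F7 | step 9 | (4aR,7R,8aR)-7-[(tert-butyldimethylsilyl)oxy]-2,5,5,8a-tetramethyl-4a,5,6,7,8,8a-hexahydronaphthalen-1(4H)-one | O=C1C(C)=CC[C@@H]2C(C)(C)C[C@@H](O[Si](C)(C)C(C)(C)C)C[C@@]12C
F8 | step 9 | tertiary allylic alcohol from 1,2-addition at C9 of F7: 2-O-TBS-13-O-TMS-ent-labda-7,14-diene-2,9,13-triol (C9 epimers) | C=C[C@@](C)(O[Si](C)(C)C)CCC1(O)C(C)=CC[C@@H]2C(C)(C)C[C@@H](O[Si](C)(C)C(C)(C)C)C[C@@]12C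
F9 | step 9 | transposed enone: 2-(tert-butyldimethylsilyloxy)-13-(trimethylsilyloxy)-ent-labda-8,14-dien-7-one | C=C[C@@](C)(O[Si](C)(C)C)CCC1=C(C)C(=O)C[C@@H]2C(C)(C)C[C@@H](O[Si](C)(C)C(C)(C)C)C[C@@]12C
F10 | step 9 | enol triflate: 2-(tert-butyldimethylsilyloxy)-13-(trimethylsilyloxy)-ent-labda-7,14-dien-7-yl trifluoromethanesulfonate (H-9 cis to H-5) | C=C[C@@](C)(O[Si](C)(C)C)CC[C@@H]1C(C)=C(OS(=O)(=O)C(F)(F)F)C[C@@H]2C(C)(C)C[C@@H](O[Si](C)(C)C(C)(C)C)C[C@@]12C
F11 | step 9 | 2-O-(tert-butyldimethylsilyl) 13-O-(trimethylsilyl) ether of 14 | C=C[C@@](C)(O[Si](C)(C)C)CC[C@@H]1C(C)=CC[C@@H]2C(C)(C)C[C@@H](O[Si](C)(C)C(C)(C)C)C[C@@]12C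
A1 | direct plan | (4R,6E)-2,6-dimethyl-8-(phenylsulfonyl)octa-1,6-dien-4-ol | C=C(C)C[C@@H](O)C/C(C)=C/CS(=O)(=O)c1ccccc1
A2 | direct plan | (3S,6E)-8-chloro-3,7-dimethylocta-1,6-dien-3-ol | C=C[C@@](C)(O)CC/C=C(\C)CCl
A3 | direct plan | (4R,6E,10E,14S)-14-(formyloxy)-2,6,10,14-tetramethylhexadeca-1,6,10,15-tetraen-4-yl 3-methylbut-2-enoate | C=C[C@@](C)(OC=O)CC/C=C(\C)CC/C=C(\C)C[C@H](OC(=O)C=C(C)C)CC(C)=C
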